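**Retrosynthetic overview**
1. The target is reached from a tertiary chroman-4-yl pinacol boronate by cleavage of the methoxymethyl ether at the C5 oxygen and stereoretentive exchange of C4–B for C4–H.
2. Key disconnection C3–C4: the boronate comes from an open-chain diarylmethyl N,N-diisopropylcarbamate whose O1–C2 arm ends in a C3–B(pin) group. After lithiation at C4 a seven-membered cyclic boronate complex forms and contracts by a 1,2-metalate shift to the dihydropyran ring, the only ring that is built (the benzene and naphthalene rings are bought).
3. Enabling feature: C4 is doubly benzylic, between C4a of the benzo ring and C1 of the naphthalene ring, so its carbamate is easily lithiated. O1 on C8a holds C3 within reach of C4, and the C5 oxygen peri to C4 forces the naphthyl group pseudoaxial, trans to the C2 methyl group.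
4. The carbamate comes from the aryllithium of 1-bromo-4,5-dimethoxynaphthalene and a salicylaldehyde-type aldehyde (C4–naphthyl bond), followed by O-carbamoylation and copper-catalysed borylation of the C3–Cl bond.
5. C2 comes from the chiral pool: Mitsunobu inversion of (S)-1-chloropropan-2-ol with 2-hydroxy-6-(methoxymethoxy)benzaldehyde makes the O1–C2 bond.

Key step: step 5

Assumption: the carbamates and the intermediates between them that carry the carbinol carbon (the future C4) are taken as mixtures of both epimers at that carbon, which is planarised in the key step; chroman numbering (O1, C2, C3, C4, C4a, C5–C8, C8a) is used for the open-chain precursors as well.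

**Route**

Step 1
Reactants: 1 1,8-dimethoxynaphthalene
Product: 2 1-bromo-4,5-dimethoxynaphthalene
Conditions: NBS, MeCN, 0 °C → rt
Reagents that add atoms: N-bromosuccinimide, O=C1CCC(=O)N1Br
Why: Electrophilic aromatic bromination of the strongly activated naphthalene should take place para to a methoxy group (C4), the usual site of substitution in 1-alkoxynaphthalenes.

Step 2
Reactants: 3 2-hydroxy-6-(methoxymethoxy)benzaldehyde; 4 (S)-1-chloropropan-2-ol
Product: 5 2-{[(2R)-1-chloropropan-2-yl]oxy}-6-(methoxymethoxy)benzaldehyde
Conditions: PPh3, DIAD, THF, 0 °C → rt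
Reagents that add atoms: none
Why: In this Mitsunobu etherification the acidic phenol displaces the activated secondary alcohol with inversion, so the (S)-alcohol should give the (2R)-aryl ether that becomes C2 of the target, the primary chloride being inert.

Step 3
Reactants: 2 1-bromo-4,5-dimethoxynaphthalene; 5 2-{[(2R)-1-chloropropan-2-yl]oxy}-6-(methoxymethoxy)benzaldehyde
Product: 8 [2-{[(2R)-1-chloropropan-2-yl]oxy}-6-(methoxymethoxy)phenyl](4,5-dimethoxynaphthalen-1-yl)methyl N,N-diisopropylcarbamate (both epimers at the carbinol carbon), via aryllithium 6 (not isolated), via lithium alkoxide 7 (not isolated)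
Conditions: n-BuLi, THF, −78 °C; then 5, −78 °C; then iPr2NCOCl, −78 → 60 °C
Reagents that add atoms: N,N-diisopropylcarbamoyl chloride, CC(C)N(C(C)C)C(Cl)=O
Why: Bromine–lithium exchange, 1,2-addition of the aryllithium to the aldehyde (much faster at −78 °C than attack at the primary chloride) and O-carbamoylation of the alkoxide in the same flask should give the carbamate; the new carbinol centre forms without control, which does not matter because it is planarised in step 5.

Step 4
Reactants: 8 [2-{[(2R)-1-chloropropan-2-yl]oxy}-6-(methoxymethoxy)phenyl](4,5-dimethoxynaphthalen-1-yl)methyl N,N-diisopropylcarbamate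
Product: 9 (4,5-dimethoxynaphthalen-1-yl)[2-(methoxymethoxy)-6-{[(2R)-1-(4,4,5,5-tetramethyl-1,3,2-dioxaborolan-2-yl)propan-2-yl]oxy}phenyl]methyl N,N-diisopropylcarbamate (both epimers at the carbinol carbon)
Conditions: B2pin2, CuI (10 mol %), PPh3, LiOMe, Bu4NI, DMF, 40 °C
Reagents that add atoms: bis(pinacolato)diboron, CC1(C)OB(OC1(C)C)B1OC(C)(C)C(C)(C)O1
Why: Copper-catalysed borylation of an unactivated primary alkyl halide with B2pin2 (boryl-copper substitution, the chloride being activated in the flask by iodide exchange) should tolerate the carbamate, the acetal and the aryl ethers and does not touch C2.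

Step 5
Reactants: 9 (4,5-dimethoxynaphthalen-1-yl)[2-(methoxymethoxy)-6-{[(2R)-1-(4,4,5,5-tetramethyl-1,3,2-dioxaborolan-2-yl)propan-2-yl]oxy}phenyl]methyl N,N-diisopropylcarbamate
Product: 12 2-[(2R,4S)-4-(4,5-dimethoxynaphthalen-1-yl)-5-(methoxymethoxy)-2-methyl-3,4-dihydro-2H-1-benzopyran-4-yl]-4,4,5,5-tetramethyl-1,3,2-dioxaborolane, via lithiated carbamate 10 (not isolated), via cyclic boronate complex 11 (not isolated)
Conditions: LDA (1.3 equiv), THF, −78 °C; then −78 → 25 °C
Reagents that add atoms: none
Why: Proposed new method: LDA removes the doubly benzylic C4–H next to the carbamate oxygen, both carbinol epimers giving the same configurationally labile carbanion 10, which adds to the tethered boronate to form the seven-membered cyclic boronate complex 11; the B–C3 bond then migrates to C4 antiperiplanar to the leaving carbamate, so the C3–C4 bond forms while the former aldehyde oxygen is expelled. The closest known reaction type is the intermolecular lithiation–borylation of benzylic carbamates with alkyl pinacol boronates (1,2-metalate rearrangement), which has not been run as a ring closure on a diarylmethyl carbamate with an internal boronate. The dihydropyran ring is closed by contraction of the seven-membered boracycle to the six-membered ring, in effect a 6-exo-tet attack of C3 on C4 with boron as the carrier; a carbon–boron bond is used because a C3–Li or C3–Mg bond would expel the aryloxide from C2. The new stereocentre C4 is controlled by the C2 methyl group, equatorial in the chair-like transition state, and by 1,3-allylic strain with the C5 methoxymethoxy group, which should put the bulky naphthyl group pseudoaxial and the boronate (small on a ring carbon because of its planar boron and long C–B bond) pseudoequatorial beside C5, that is in the place of the future C4–H of the (2R,4S) target. The step needs C3 to migrate in preference to a pinacol oxygen and needs one C4 epimer; C3 is the only carbon on boron, formation of 11 from the stabilised carbanion should be reversible so that both epimeric complexes drain through the less strained transition state, and the ring torsion B–C3–C2–O1 in 11 cannot become antiperiplanar, which blocks β-elimination of the aryloxide.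

Step 6
Reactants: 12 2-[(2R,4S)-4-(4,5-dimethoxynaphthalen-1-yl)-5-(methoxymethoxy)-2-methyl-3,4-dihydro-2H-1-benzopyran-4-yl]-4,4,5,5-tetramethyl-1,3,2-dioxaborolane
Product: 13 (2R,4S)-4-(4,5-dimethoxynaphthalen-1-yl)-5-(methoxymethoxy)-2-methyl-3,4-dihydro-2H-1-benzopyran
Conditions: CsF, H2O (1.5 equiv), 1,4-dioxane, 45 °C
Reagents that add atoms: none
Why: Fluoride-promoted protodeboronation of tertiary diarylalkyl pinacol boronates with CsF and a little water is known to go with retention, so hydrogen should take the place of boron and C4 becomes S, trans to the C2 methyl group.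

Step 7
Reactants: 13 (2R,4S)-4-(4,5-dimethoxynaphthalen-1-yl)-5-(methoxymethoxy)-2-methyl-3,4-dihydro-2H-1-benzopyran
Product: 14 (2R,4S)-4-(4,5-dimethoxynaphthalen-1-yl)-2-methyl-3,4-dihydro-2H-1-benzopyran-5-ol (cladonaphchrom A)
Conditions: HCl, MeOH, 40 °C
Reagents that add atoms: none
Why: Acid-catalysed cleavage of the methoxymethyl acetal (transacetalisation to dimethoxymethane) should free the C5 phenol without touching the aryl methyl ethers, the chroman ether or either stereocentre.

**Compound list**
1 | 1,8-dimethoxynaphthalene | COc1cccc2cccc(OC)c12 | starting material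
2 | 1-bromo-4,5-dimethoxynaphthalene | COc1cccc2c(Br)ccc(OC)c12 | intermediate
3 | 2-hydroxy-6-(methoxymethoxy)benzaldehyde | COCOc1cccc(O)c1C=O | starting material
4 | (S)-1-chloropropan-2-ol | C[C@H](O)CCl | starting material
5 | 2-{[(2R)-1-chloropropan-2-yl]oxy}-6-(methoxymethoxy)benzaldehyde | ClC[C@@H](C)Oc1cccc(OCOC)c1C=O | intermediate
6 | (4,5-dimethoxynaphthalen-1-yl)lithium | [Li]c1ccc(OC)c2c(OC)cccc12 | intermediate (not isolated)
7 | lithium [2-{[(2R)-1-chloropropan-2-yl]oxy}-6-(methoxymethoxy)phenyl](4,5-dimethoxynaphthalen-1-yl)methanolate, both carbinol epimers | [Li]OC(c1ccc(OC)c2c(OC)cccc12)c1c(O[C@H](C)CCl)cccc1OCOC | intermediate (not isolated)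
8 | [2-{[(2R)-1-chloropropan-2-yl]oxy}-6-(methoxymethoxy)phenyl](4,5-dimethoxynaphthalen-1-yl)methyl N,N-diisopropylcarbamate, both carbinol epimers | CC(C)N(C(C)C)C(=O)OC(c1ccc(OC)c2c(OC)cccc12)c1c(O[C@H](C)CCl)cccc1OCOC | intermediate
9 | (4,5-dimethoxynaphthalen-1-yl)[2-(methoxymethoxy)-6-{[(2R)-1-(4,4,5,5-tetramethyl-1,3,2-dioxaborolan-2-yl)propan-2-yl]oxy}phenyl]methyl N,N-diisopropylcarbamate, both carbinol epimers | CC(C)N(C(C)C)C(=O)OC(c1ccc(OC)c2c(OC)cccc12)c1c(O[C@H](C)CB2OC(C)(C)C(C)(C)O2)cccc1OCOC | intermediate
10 | α-lithiated carbamate of 9 (lithium on the carbinol carbon) | [Li]C(OC(=O)N(C(C)C)C(C)C)(c1ccc(OC)c2c(OC)cccc12)c1c(O[C@H](C)CB2OC(C)(C)C(C)(C)O2)cccc1OCOC | intermediate (not isolated)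
11 | lithium salt of the seven-membered cyclic boronate complex (ring C4–B–C3–C2–O1–C8a–C4a; boron spiro to the pinacolate; C4 carries the naphthyl and carbamoyloxy groups; (2R)) | [Li+].CC(C)N(C(C)C)C(=O)OC1(c2ccc(OC)c3c(OC)cccc23)c2c(OCOC)cccc2O[C@H](C)C[B-]13OC(C)(C)C(C)(C)O3 | intermediate (not isolated)
12 | 2-[(2R,4S)-4-(4,5-dimethoxynaphthalen-1-yl)-5-(methoxymethoxy)-2-methyl-3,4-dihydro-2H-1-benzopyran-4-yl]-4,4,5,5-tetramethyl-1,3,2-dioxaborolane | COc1cccc2c([C@]3(B5OC(C)(C)C(C)(C)O5)C[C@@H](C)Oc4cccc(OCOC)c43)ccc(OC)c12 | intermediate
13 | (2R,4S)-4-(4,5-dimethoxynaphthalen-1-yl)-5-(methoxymethoxy)-2-methyl-3,4-dihydro-2H-1-benzopyran | COc1cccc2c([C@@H]3C[C@@H](C)Oc4cccc(OCOC)c43)ccc(OC)c12 | intermediate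
14 | (2R,4S)-4-(4,5-dimethoxynaphthalen-1-yl)-2-methyl-3,4-dihydro-2H-1-benzopyran-5-ol (cladonaphchrom A, 2,4-trans) | COc1cccc2c([C@@H]3C[C@@H](C)Oc4cccc(O)c43)ccc(OC)c12 | target

**Step count**
Total steps: 7. Longest linear sequence: 6 steps (steps 2–7 from 3 and 4; equally steps 1 and 3–7 from 1).

**Steps most likely to fail**

1. Step 5 (the proposed new method). The carbanion may not engage the boronate before 1,2-migration of the carbamoyl group, the base may trigger β-elimination of the aryloxide from the boronate arm, a pinacol oxygen may migrate instead of C3, or facial selectivity at C4 may be poor.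

2. Step 4. Substitution at the β-branched, β-oxygenated primary chloride may be slow, and the C3 radical or alkylcopper intermediate may lose the aryloxide by β-scission or elimination. The fallback sets out from 8 and makes C3 the electrophile at the diarylmethane oxidation level. H2, Pd/C (palladium on carbon), EtOAc, rt should hydrogenolyse the doubly benzylic C–O bond, leaving the alkyl chloride, acetal and naphthalene intact, to give 1-[(2-{[(2R)-1-chloropropan-2-yl]oxy}-6-(methoxymethoxy)phenyl)methyl]-4,5-dimethoxynaphthalene F1. s-BuLi, TMEDA, THF, −78 → 0 °C should then effect lateral lithiation and 6-exo-tet alkylation of the diarylmethyl anion by the chloride; C3 approaches C4 on the side of its hydrogen, so the naphthyl group ends pseudoaxial. The route is rejoined at 13.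

3. Step 6. Protodeboronation at the congested tertiary centre may be slow, or stereochemical fidelity may be lost if a free carbanion is protonated from the wrong face.

**Further compounds**
F1 | step 4 | 1-[(2-{[(2R)-1-chloropropan-2-yl]oxy}-6-(methoxymethoxy)phenyl)methyl]-4,5-dimethoxynaphthalene | COc1cccc2c(Cc3c(O[C@H](C)CCl)cccc3OCOC)ccc(OC)c12
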